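**Retrosynthetic overview**
- The strategy rests on two features of the single ring, the 1,2-dioxane O1–O2–C3–C4–C5–C6. C6 is a fully substituted carbon bearing O1, an ethyl group and the unsaturated C7, so with C7 as an alkyne carbon it is a tertiary propargylic centre that can ionise. C3, which bears O2, lies β to the C1 carboxyl and can be the ketone of a β-keto ester.
- The ring is closed in one operation: H2O2 forms C6–O1 by SN1 substitution of a tertiary propargylic alcohol and O2–C3 by addition to the ketone. C3–H then comes from axial silane reduction of the 1,2-dioxan-3-ol.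
- The C7≡C8 alkyne is converted by syn-hydrostannation and iodination into the (E)-vinyl iodide. The C8–C9 bond is made by Negishi coupling with the C9–C14 alkylzinc, whose C10 centre comes from an Evans ethylation. Ester hydrolysis is last.
- The keto ester comes from a γ-lactone and the enolate of methyl acetate, and the lactone from a γ-keto acid and a butynylcerium reagent. C4 is set by Evans alkylation with 1-bromobut-2-yne, and the C6 ketone by gold-catalysed, carboxyl-assisted alkyne hydration.

Key step: step 7

Remark: numbering follows the acid (C1 = CO2H, ring O1–O2–C3–C4–C5–C6 with O1 on C6, side chain C7–C14), and the target is read from its SMILES as (3S,4R,6S,7E,10R,11E). Enolates and other salts formed by simple deprotonation are treated as forms of their parent compounds and carry no number. The alkynyl carbinol carbon (future C6) is carried as a mixture of epimers up to the key step.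

**Route**

Step 1
Reactants: 1 (4S)-4-benzyl-1,3-oxazolidin-2-one; 2 butanoyl chloride
Product: 3 (4S)-4-benzyl-3-butanoyl-1,3-oxazolidin-2-one
Conditions: n-BuLi, THF, −78 °C; then 2, −78 → 0 °C
Reagents that add atoms: none
Why: N-acylation of the lithiated oxazolidinone by the acid chloride is the standard preparation of an Evans imide and forms no stereocentre.

Step 2
Reactants: 3; 4 1-bromobut-2-yne
Product: 5 (4S)-4-benzyl-3-[(2R)-2-ethylhex-4-ynoyl]-1,3-oxazolidin-2-one
Conditions: NaN(SiMe3)2, THF, −78 °C; then 4, −78 → −40 °C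
Reagents that add atoms: none
Why: Evans alkylation, in which the chelated Z-sodium enolate is attacked by the reactive propargylic bromide on the face opposite the benzyl group, should set the future C4 as R.

Step 3
Reactants: 5; 6 hydrogen peroxide
Product: 8 (2R)-2-ethylhex-4-ynoic acid, via peroxy acid 7 (not isolated)
Conditions: LiOH, 30% aq. H2O2, THF/H2O, 0 °C; then aq. Na2SO3; 1 M HCl
Reagents that add atoms: none
Why: Hydroperoxide-mediated imide cleavage (LiOOH attacks the exocyclic carbonyl) followed by sulfite reduction of the peroxy acid should release the acid without touching the α-stereocentre, and the auxiliary is recovered.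

Step 4
Reactants: 8
Product: 10 (2R)-2-ethyl-4-oxohexanoic acid, via enol lactone 9 (not isolated)
Conditions: AuCl (5 mol%), K2CO3 (10 mol%), MeCN, rt; then 1 M aq. HCl, THF, rt
Reagents that add atoms: water, O
Why: Gold-catalysed 5-exo-dig cycloisomerisation of the 4-alkynoic acid (anti-oxyauration, protodeauration) places oxygen on the future C6 only, and hydrolysis of the Z-enol lactone then gives the γ-keto acid, a regioselective alkyne hydration through carboxyl participation.

Step 5
Reactants: 10; 11 but-1-yne
Product: 13 (3R)-5-(but-1-yn-1-yl)-3,5-diethyloxolan-2-one (both C5 epimers), via hydroxy acid 12 (not isolated)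
Conditions: 11, n-BuLi, THF, −78 °C; CeCl3, −78 °C; then 10 (3.2 equiv of reagent per acid), −78 → −20 °C; 1 M HCl; then TsOH·H2O (5 mol%), CH2Cl2, rt
Reagents that add atoms: none
Why: 1,2-Addition of the weakly basic alkynylcerium reagent to the ketone of the carboxylate salt (organocerium addition, which suppresses enolisation) and acid-catalysed lactonisation of the γ-hydroxy acid should give the lactone; both epimers at the new carbinol carbon are acceptable because step 7 converges them.

Step 6
Reactants: 13; 14 methyl acetate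
Product: 15 methyl (4R)-4,6-diethyl-6-hydroxy-3-oxodec-7-ynoate (both C6 epimers, in equilibrium with its five-membered lactol)
Conditions: LiN(iPr)2, 14 (3 equiv), THF, −78 °C; then 13, −78 → −40 °C; AcOH quench at −78 °C
Reagents that add atoms: none
Why: Claisen-type acylation of the ester enolate by the γ-lactone; the adduct is held as the chelated C2 enolate of the β-keto ester, which stops a second addition and shields C4 from epimerisation.

Step 7
Reactants: 15; 6 hydrogen peroxide
Product: 17 methyl 2-[(3S,4R,6S)-6-(but-1-yn-1-yl)-4,6-diethyl-3-hydroxy-1,2-dioxan-3-yl]acetate, via hydroperoxy ketone 16 (not isolated)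
Conditions: 50% aq. H2O2 (20 equiv), conc. H2SO4 (0.3 equiv), MeCN, 0 °C → rt, held until the C6 epimers have converged; NaHCO3 work-up without reductive quench
Reagents that add atoms: none
Why: Protonation of the tertiary propargylic hydroxyl of 15 (or of the ring oxygen of its lactol form) gives the C6 carbocation, which the large excess of hydrogen peroxide captures as hydroperoxide 16, and the hydroperoxy oxygen then adds to the C3 ketone to give the peroxy-hemiketal. The closest known reactions are the acid-catalysed perhydrolysis of tertiary acetylenic carbinols with H2O2 and H2SO4 and the spontaneous closure of γ-hydroperoxy ketones to 1,2-dioxan-3-ols. The 1,2-dioxane ring closes in the 6-exo-trig mode (O2 onto the C3 carbonyl) after intermolecular formation of the C6–O1 bond. C6 is set under thermodynamic control relative to the fixed C4 centre: ring opening at C3 and re-ionisation at C6 should let both epimers drain into the chair that carries the two ethyl groups equatorial and the slim butynyl group axial, while C3 settles as the anomer with axial hydroxyl and equatorial CH2CO2Me and is erased in step 8. The step needs capture by H2O2 to outrun Meyer–Schuster and Rupe rearrangement of the cation, which the α-effect nucleophile in large excess at low temperature should secure, and it needs C4 to stay intact, which the β-keto ester secures by enolising towards C2 and not towards C4.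

Step 8
Reactants: 17
Product: 18 methyl 2-[(3S,4R,6S)-6-(but-1-yn-1-yl)-4,6-diethyl-1,2-dioxan-3-yl]acetate
Conditions: Et3SiH (5 equiv), Me3SiOTf (2.2 equiv), CH2Cl2, −78 °C; sat. aq. NaHCO3
Reagents that add atoms: none
Why: Ionic hydrogenation of the hemiketal (silane reduction through the peroxycarbenium ion C3=O2+): hydride should add along the axial trajectory to the half-chair that keeps the C4 and C6 ethyl groups pseudo-equatorial, so that C3–H is axial and CH2CO2Me equatorial and trans to the C4 ethyl (3S), while −78 °C and excess silane favour hydride capture over proton loss from C2.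

Step 9
Reactants: 18
Product: 19 methyl 2-[(3S,4R,6S)-4,6-diethyl-6-[(1E)-2-(tributylstannyl)but-1-en-1-yl]-1,2-dioxan-3-yl]acetate
Conditions: Bu3SnH (1.3 equiv, syringe pump), PdCl2(PPh3)2 (5 mol%), THF, 0 °C, dark
Reagents that add atoms: tributyltin hydride, CCCC[SnH](CCCC)CCCC
Why: Palladium-catalysed hydrostannation is a syn addition in which tin goes to C8, the alkyne carbon remote from the fully substituted C6, so the (E)-stannane with H on C7 and C6 cis to the C8 ethyl should form; slow addition in the dark keeps tin radicals, which would attack the O–O bond, at a low level.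

Step 10
Reactants: 19
Product: 20 methyl 2-[(3S,4R,6S)-4,6-diethyl-6-[(1E)-2-iodobut-1-en-1-yl]-1,2-dioxan-3-yl]acetate
Conditions: I2 (1.1 equiv), CH2Cl2, 0 °C
Reagents that add atoms: iodine, II
Why: Iododestannylation (ipso substitution at the vinyl–tin bond) proceeds with retention of alkene geometry and should leave the dialkyl peroxide and the ester untouched.

Step 11
Reactants: 21 (3E)-hex-3-enoic acid; 1
Product: 23 (4S)-4-benzyl-3-[(3E)-hex-3-enoyl]-1,3-oxazolidin-2-one, via mixed anhydride 22 (not isolated)
Conditions: t-BuCOCl, Et3N, THF, −20 °C; then 1, LiCl, −20 °C → rt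
Reagents that add atoms: pivaloyl chloride, CC(C)(C)C(Cl)=O (its acyl group is carried by intermediate 22 only)
Why: Mixed-anhydride N-acylation of the oxazolidinone with LiCl and Et3N is mild enough to keep the β,γ-double bond out of conjugation.

Step 12
Reactants: 23; 24 ethyl trifluoromethanesulfonate
Product: 25 (4S)-4-benzyl-3-[(2S,3E)-2-ethylhex-3-enoyl]-1,3-oxazolidin-2-one
Conditions: NaN(SiMe3)2, THF, −78 °C; then 24, −78 → −50 °C; cold NH4Cl quench
Reagents that add atoms: none
Why: Evans alkylation of the Z-sodium dienolate at its α-carbon by the reactive ethyl triflate, again anti to the benzyl group, should set the future C10 (2S in the imide, 10R in the target).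

Step 13
Reactants: 25
Product: 26 (2S,3E)-2-ethylhex-3-en-1-ol
Conditions: LiBH4, MeOH (1 equiv), Et2O, 0 °C
Reagents that add atoms: none
Why: Reductive cleavage of the imide with lithium borohydride gives the primary alcohol and returns the auxiliary without deprotonating the allylic α-centre.

Step 14
Reactants: 26
Product: 27 (3S,4E)-3-(iodomethyl)hept-4-ene
Conditions: I2, PPh3, imidazole, CH2Cl2, 0 °C → rt
Reagents that add atoms: iodine, II
Why: Appel-type iodination of the primary alcohol is an SN2 displacement at the future C9, which is not a stereocentre.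

Step 15
Reactants: 20; 27
Product: 29 methyl 2-[(3S,4R,6S)-6-[(1E,4R,5E)-2,4-diethylocta-1,5-dien-1-yl]-4,6-diethyl-1,2-dioxan-3-yl]acetate, via alkylzinc iodide 28 (not isolated)
Conditions: 27, Zn (activated with BrCH2CH2Br and Me3SiCl), LiCl, THF, 40 °C; then 20, Pd(dppf)Cl2 (5 mol%), THF, rt
Reagents that add atoms: zinc, [Zn] (carried by intermediate 28 only)
Why: Negishi coupling: LiCl-assisted zinc insertion into the primary iodide and palladium-catalysed sp2–sp3 coupling with the vinyl iodide should form C8–C9 with retention of the E geometry under base-free conditions that the peroxide and its C3–H tolerate.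

Step 16
Reactants: 29
Product: 30 2-[(3S,4R,6S)-6-[(1E,4R,5E)-2,4-diethylocta-1,5-dien-1-yl]-4,6-diethyl-1,2-dioxan-3-yl]acetic acid
Conditions: LiOH, THF/H2O (3:1), 0 °C → rt; 1 M HCl to pH 3 at 0 °C
Reagents that add atoms: lithium hydroxide, [Li+].[OH-]
Why: Saponification of the methyl ester (acyl–oxygen cleavage) at 0 °C should be fast relative to base-induced opening of the peroxide (retro-Michael or Kornblum–DeLaMare), and mild acidification gives the acid.

**Compound list**
1 | (4S)-4-benzyl-1,3-oxazolidin-2-one | O=C1N[C@@H](Cc2ccccc2)CO1 | starting material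
2 | butanoyl chloride | CCCC(Cl)=O | starting material
3 | (4S)-4-benzyl-3-butanoyl-1,3-oxazolidin-2-one | CCCC(=O)N1[C@@H](Cc2ccccc2)COC1=O | intermediate
4 | 1-bromobut-2-yne | CC#CCBr | starting material
5 | (4S)-4-benzyl-3-[(2R)-2-ethylhex-4-ynoyl]-1,3-oxazolidin-2-one | CC[C@H](CC#CC)C(=O)N1[C@@H](Cc2ccccc2)COC1=O | intermediate
6 | hydrogen peroxide | OO | starting material
7 | (2R)-2-ethylhex-4-yneperoxoic acid | CC[C@H](CC#CC)C(=O)OO | intermediate (not isolated)
8 | (2R)-2-ethylhex-4-ynoic acid | CC[C@H](CC#CC)C(=O)O | intermediate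
9 | (3R,5Z)-3-ethyl-5-ethylideneoxolan-2-one | CC[C@@H]1C/C(=C/C)OC1=O | intermediate (not isolated)
10 | (2R)-2-ethyl-4-oxohexanoic acid | CC[C@H](CC(=O)CC)C(=O)O | intermediate
11 | but-1-yne | CCC#C | starting material
12 | (2R)-2,4-diethyl-4-hydroxyoct-5-ynoic acid (C4 epimers) | CCC#CC(O)(CC)C[C@@H](CC)C(=O)O | intermediate (not isolated)
13 | (3R)-5-(but-1-yn-1-yl)-3,5-diethyloxolan-2-one (C5 epimers) | CCC#CC1(CC)C[C@@H](CC)C(=O)O1 | intermediate
14 | methyl acetate | COC(C)=O | starting material
15 | methyl (4R)-4,6-diethyl-6-hydroxy-3-oxodec-7-ynoate (C6 epimers) | CCC#CC(O)(CC)C[C@@H](CC)C(=O)CC(=O)OC | intermediate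
16 | methyl (4R)-4,6-diethyl-6-hydroperoxy-3-oxodec-7-ynoate (C6 epimers) | CCC#CC(OO)(CC)C[C@@H](CC)C(=O)CC(=O)OC | intermediate (not isolated)
17 | methyl 2-[(3S,4R,6S)-6-(but-1-yn-1-yl)-4,6-diethyl-3-hydroxy-1,2-dioxan-3-yl]acetate | CCC#C[C@]1(CC)C[C@@H](CC)[C@](O)(CC(=O)OC)OO1 | intermediate
18 | methyl 2-[(3S,4R,6S)-6-(but-1-yn-1-yl)-4,6-diethyl-1,2-dioxan-3-yl]acetate | CCC#C[C@]1(CC)C[C@@H](CC)[C@H](CC(=O)OC)OO1 | intermediate
19 | methyl 2-[(3S,4R,6S)-4,6-diethyl-6-[(1E)-2-(tributylstannyl)but-1-en-1-yl]-1,2-dioxan-3-yl]acetate | CC/C(=C\[C@]1(CC)C[C@@H](CC)[C@H](CC(=O)OC)OO1)[Sn](CCCC)(CCCC)CCCC | intermediate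
20 | methyl 2-[(3S,4R,6S)-4,6-diethyl-6-[(1E)-2-iodobut-1-en-1-yl]-1,2-dioxan-3-yl]acetate | CC/C(I)=C\[C@]1(CC)C[C@@H](CC)[C@H](CC(=O)OC)OO1 | intermediate
21 | (3E)-hex-3-enoic acid | CC/C=C/CC(=O)O | starting material
22 | 2,2-dimethylpropanoic (3E)-hex-3-enoic anhydride | CC/C=C/CC(=O)OC(=O)C(C)(C)C | intermediate (not isolated)
23 | (4S)-4-benzyl-3-[(3E)-hex-3-enoyl]-1,3-oxazolidin-2-one | CC/C=C/CC(=O)N1[C@@H](Cc2ccccc2)COC1=O | intermediate
24 | ethyl trifluoromethanesulfonate | CCOS(=O)(=O)C(F)(F)F | starting material
25 | (4S)-4-benzyl-3-[(2S,3E)-2-ethylhex-3-enoyl]-1,3-oxazolidin-2-one | CC/C=C/[C@H](CC)C(=O)N1[C@@H](Cc2ccccc2)COC1=O | intermediate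
26 | (2S,3E)-2-ethylhex-3-en-1-ol | CC/C=C/[C@H](CC)CO | intermediate
27 | (3S,4E)-3-(iodomethyl)hept-4-ene | CC/C=C/[C@H](CC)CI | intermediate
28 | [(2S,3E)-2-ethylhex-3-en-1-yl]zinc iodide | CC/C=C/[C@H](CC)C[Zn]I | intermediate (not isolated)
29 | methyl 2-[(3S,4R,6S)-6-[(1E,4R,5E)-2,4-diethylocta-1,5-dien-1-yl]-4,6-diethyl-1,2-dioxan-3-yl]acetate | CC/C=C/[C@H](CC)C/C(=C/[C@]1(CC)C[C@@H](CC)[C@H](CC(=O)OC)OO1)CC | intermediate
30 | 2-[(3S,4R,6S)-6-[(1E,4R,5E)-2,4-diethylocta-1,5-dien-1-yl]-4,6-diethyl-1,2-dioxan-3-yl]acetic acid | CC/C=C/[C@H](CC)C/C(=C/[C@]1(CC)C[C@@H](CC)[C@H](CC(=O)O)OO1)CC | target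

**Step count**
Total: 16 steps. Longest linear sequence: 12 steps (steps 1–10, 15 and 16) from compound 1; the side chain takes steps 11–14.

**Steps most likely to fail**

Step 7. The β-keto ester may drain through its five-membered lactol into 2-alkylidene-tetrahydrofuran or hydroperoxy-ketal products faster than C6 ionises. The cation may also rearrange (Meyer–Schuster) before capture, or the C6 epimers may fail to interconvert so that the ring closes without selection. The fallback removes the ketone before the perhydrolysis and closes the ring by conjugate addition. It sets out from 15 and comes back at 18, so step 8 is bypassed as well.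
- NaBH4 in MeOH at −20 °C reduces the C3 ketone to methyl (4R)-4,6-diethyl-3,6-dihydroxydec-7-ynoate F1.
- MsCl and Et3N convert the secondary hydroxyl into methyl (4R)-4,6-diethyl-6-hydroxy-3-(methanesulfonyloxy)dec-7-ynoate F2, which DBU at 0 °C eliminates to methyl (2E,4R)-4,6-diethyl-6-hydroxydec-2-en-7-ynoate F3.
- Perhydrolysis with 50% H2O2 and H2SO4, now on a plain tertiary propargylic alcohol, gives methyl (2E,4R)-4,6-diethyl-6-hydroperoxydec-2-en-7-ynoate F4.
- Et2NH in CF3CH2OH closes F4 by 6-exo-trig peroxy-Michael addition, with C3 under thermodynamic control. This should give 18 together with its C6 epimer, methyl 2-[(3S,4R,6R)-6-(but-1-yn-1-yl)-4,6-diethyl-1,2-dioxan-3-yl]acetate F5, which is removed by chromatography.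

Step 8. The peroxycarbenium ion may lose a C2 proton to give the exocyclic enoate instead of accepting hydride, or the silyl triflate may ionise the tertiary propargylic C6–O1 bond so that the ring is lost. The fallback places the C3 hydrogen before the ring is made, by running the same closure at the aldehyde oxidation level and adding C1–C2 afterwards. It sets out from 13 and comes back at 18.
- iBu2AlH in CH2Cl2 at −78 °C gives the lactol (3R)-5-(but-1-yn-1-yl)-3,5-diethyloxolan-2-ol F6.
- H2O2 and H2SO4 as in step 7 should convert it, with the same convergence at C6, into the peroxy-hemiacetal (4R,6S)-6-(but-1-yn-1-yl)-4,6-diethyl-1,2-dioxan-3-ol F7.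
- Wittig olefination of its open hydroperoxy-aldehyde form with Ph3P=CHCO2Me gives the (6S) epimer of the hydroperoxy enoate F4 of the first fallback, which Et2NH closes by peroxy-Michael addition to 18.

Step 9. Tin hydride or zerovalent palladium may reduce the O–O bond (radical chain or insertion), or tin may be delivered to C7 as well as C8. The fallback is a platinum-catalysed syn-hydrosilylation, which runs without tin radicals. It sets out from 18 and comes back at 20.
- Et3SiH with Pt2[(CH2=CHSiMe2)2O]3 and P(tBu)3 in THF should place silicon on the less hindered C8 and give methyl 2-[(3S,4R,6S)-4,6-diethyl-6-[(1E)-2-(triethylsilyl)but-1-en-1-yl]-1,2-dioxan-3-yl]acetate F8.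
- Iododesilylation with N-iodosuccinimide in (CF3)2CHOH at 0 °C, with retention of geometry, gives 20.

**Further compounds**
F1 | step 7 | methyl (4R)-4,6-diethyl-3,6-dihydroxydec-7-ynoate | CCC#CC(O)(CC)C[C@@H](CC)C(O)CC(=O)OC
F2 | step 7 | methyl (4R)-4,6-diethyl-6-hydroxy-3-(methanesulfonyloxy)dec-7-ynoate | CCC#CC(O)(CC)C[C@@H](CC)C(OS(C)(=O)=O)CC(=O)OC
F3 | step 7 | methyl (2E,4R)-4,6-diethyl-6-hydroxydec-2-en-7-ynoate | CCC#CC(O)(CC)C[C@@H](CC)/C=C/C(=O)OC
F4 | step 7 | methyl (2E,4R)-4,6-diethyl-6-hydroperoxydec-2-en-7-ynoate | CCC#CC(OO)(CC)C[C@@H](CC)/C=C/C(=O)OC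
F5 | step 7 | methyl 2-[(3S,4R,6R)-6-(but-1-yn-1-yl)-4,6-diethyl-1,2-dioxan-3-yl]acetate | CCC#C[C@@]1(CC)C[C@@H](CC)[C@H](CC(=O)OC)OO1
F6 | step 8 | (3R)-5-(but-1-yn-1-yl)-3,5-diethyloxolan-2-ol | CCC#CC1(CC)C[C@@H](CC)C(O)O1
F7 | step 8 | (4R,6S)-6-(but-1-yn-1-yl)-4,6-diethyl-1,2-dioxan-3-ol | CCC#C[C@]1(CC)C[C@@H](CC)C(O)OO1
F8 | step 9 | methyl 2-[(3S,4R,6S)-4,6-diethyl-6-[(1E)-2-(triethylsilyl)but-1-en-1-yl]-1,2-dioxan-3-yl]acetate | CC/C(=C\[C@]1(CC)C[C@@H](CC)[C@H](CC(=O)OC)OO1)[Si](CC)(CC)CC
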